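Per molar per minute is the unit to count this flask in: a constant of that kind, multiplied by the nucleophile in solution and by the time, gives the exponent of how much electrophile has gone.

in all of them: electrophile 0.23 M (fed, over 15 min)
- oak: nucleophile 0.30 M; solid base 0.69 M; run made earlier; the fed solution adds 0.20 times the starting volume
- ash: nucleophile 0.64 M; solid base 0.69 M; run made earlier; the fed solution adds 0.20 times the starting volume
- Friday's: nucleophile 0.250 M; solid base 0.690 M; the fed solution adds 0.20 times the starting volume; time 80 min
- Wednesday's: nucleophile 0.510 M; solid base 0.690 M; the fed solution adds 0.20 times the starting volume; time 80 min

| run | time / min | electrophile / % | target / % |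
|---|---|---|---|
| oak | 5.00 | 33.1 | 0 |
| oak | 15.0 | 96.3 | 6.0 |
| oak | 25.0 | 91.7 | 10.9 |
| oak | 40.0 | 82.8 | 18.0 |
| ash | 10.0 | 61.1 | 5.8 |
| ash | 20.0 | 85.7 | 15.2 |
| ash | 30.0 | 76.1 | 23.0 |
| ash | 40.0 | 69.3 | 32.3 |

(standard deviation of a reading: 1 percentage point)

- every charge counts on the volume at the start, and the solution that is fed holds the whole dose
- solid, in amounts per volume of the solution: solid base
- the earlier runs were read with a standard deviation of 1 percentage point
- at the start none of the solid base is in solution
- percentages count the whole charge, also what has not yet gone in

- part of the electrophile that has reacted at the end, Friday's
- part of the electrophile that has reacted at the end, Wednesday's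
- what raising the concentration of nucleophile from its lowest to its highest value here does to the part of the electrophile that has reacted (changes below 5 percentage points count as none) (it falls / no change / it rises)

Open the books on the electrophile, the charge of 0.23 M on which the readings are counted. The first entry is what still sits in the feed: in the oak run at 5.00 min the flask shows 33.1% electrophile and 0% target, so the rest of the charge is yet to come, and this entry closes at 15 min. The second entry is electrophile in the flask and the third is target, and at 40.0 min these two add up to 101% in oak and 102% in ash, so within the scatter of two readings you need no fourth entry. What you need next is how fast the third entry fills.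

After the feed, oak falls from 96.3% to 82.8% between 15.0 min and 40.0 min; read as pseudo-first-order, the natural log of that ratio per minute, divided by the nucleophile on the diluted volume, gives 0.0242 /M/min, and ash, read the same way, gives 0.0199 /M/min. I take their mean as the pace constant, the share of electrophile lost per minute for each molar of nucleophile, 0.0220 /M/min. Electrophile enters on average at mid-feed, so by 80 min it has had 72.5 min. For the nucleophile I use the diluted charge less half of what the third entry has used, as a mean over the run, and that gives me 25.1% for Friday's and 45.3% for Wednesday's, a gap of 20 percentage points.

The forecast stands above both my figures, at 29% (25% to 34%) and 47% (41% to 53%), with the verdict it rises, on the ground that “Doubling the nucleophile therefore roughly doubles the rate”.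

The flask gives 23.8% for Friday's and 43.4% for Wednesday's, and across the nucleophile range it rises, by 20 points.

    acid set free + free base ⇌ salt of the base (K = 40.0 /M, k = 2.60 /M/min)
    nucleophile + acid set free ⇌ protonated nucleophile, settled at all times (K = 1600 /M)
    electrophile + nucleophile → acid set free + target (k = 0.0310 /M/min)
    solid base ⇌ free base, rate k4*(cs4 - [free base]) while solid is left; crystals form when [free base] > cs4 (solubility = 0.160 M, k = 0.00680 /min)
    nucleophile ⇌ dormant form (K = 0.310, k = 0.0200 /min)

Friday's flask ended with 42% of its nucleophile free, less than the 76% of its electrophile still there, each counted on its own charge. Put the pace constant on the neighbour of Wednesday's charged with 2.0 M of nucleophile, with the same mean and the same 72.5 min, and you reckon 92.0%; that flask reached 91.6%, with 8.4% of its electrophile left.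

The readings come from a simulation for substances that don't exist, noise included.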